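1. I have no rate constants for these flasks, so I read one ratio from the earlier runs and commit to it before charging.

| setting | east | south-east | theta | beta |
|---|---|---|---|---|
| starting material | 0.029 M | 0.043 M | 0.043 M | 0.043 M |
| coupling partner | 1.5 equiv | 1.5 equiv | 1.50 equiv | 2.00 equiv |
| second substrate | 2 equiv | 1 equiv | 2.00 equiv | 2.00 equiv |
| remark | run made earlier | run made earlier |  |  |
| time |  |  | 20 d | 20 d |

| run | time / d | target / % | isomer of the product / % | starting material / % | cross product / % |
|---|---|---|---|---|---|
| east | 0.500 | 29 | 2 | 0 | 70 |
| east | 1.25 | 24 | 2 | 0 | 73 |
| east | 2.50 | 25 | 4 | 0 | 71 |
| east | 4.00 | 22 | 7 | 1 | 71 |
| south-east | 0.333 | 51 | 1 | 1 | 44 |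
| south-east | 0.833 | 46 | 9 | 0 | 45 |
| south-east | 1.67 | 39 | 16 | 0 | 43 |
| south-east | 4.00 | 29 | 23 | 1 | 42 |

(standard deviation of a reading: 1.5 percentage points)

- a reading or a percentage of target counts all its forms, free or not

* which of these there is most of at the end, counted by the starting material in it, theta (cross product / starting material / isomer of the product / target)
* which of these there is most of at the end, counted by the starting material in it, beta (cross product / starting material / isomer of the product / target)
* how much there is at the end of the one of these that leads, in percent of the starting material charged: theta
* how much there is at the end of the one of these that leads, in percent of the starting material charged: beta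

2. The decision is whether coupling partner stays at 1.50 equiv or goes up to 2.00 equiv. In the east run cross product reads 70% at 0.500 d and 71% at 4.00 d, so it stands flat and I take means: 71.2% in east and 43.5% in south-east.

3. I call cross product over the rest of the starting material the cross odds. They read 2.48 in east and 0.770 in south-east.

4. Second substrate over coupling partner stands twice as high in east as in south-east, while the odds rise by a factor 3.22. I keep 1.69 as the odds exponent, the logarithm of the rise in odds over the logarithm of the rise in charge ratio. It is a reading and carries their scatter. The runs also differ in concentration, and I assume that cancels from the odds.

5. Theta has east's ratio, so I expect 71.2% cross product. Beta's ratio is 0.750 of east's, which gives odds 1.53 and 60.4% cross product. By this reckoning, raising coupling partner costs about 11 percentage points of cross product, so for cross product I leave it at 1.50 equiv.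

6. The forecast has cross product leading in both flasks, with 70% in theta (60% to 78%) and 63% in beta (52% to 72%): “So the split is set early by competition between second substrate and coupling partner”. Its beta figure stands above mine.

    target ⇌ isomer of the product (K = 1.42, k = 9.55 × 10⁻⁶ /s)
    starting material + coupling partner → target (k = 0.00258 /M/s)
    starting material + second substrate → cross product (k = 0.00585 /M/s)
    second substrate + coupling partner → second product (k = 5.74 × 10⁻⁴ /M/s)
    2 starting material → self-condensation product (k = 4.31 × 10⁻⁷ /M/s)
    second substrate + target ⇌ idle adduct, settled at all times (K = 494 /M)

Theta ends at 71.0% cross product, odds 2.45 against the 2.48 I kept, and beta at 64.0%, above my 60.4%; cross product leads in both. At 0.445 d in theta the cross step uses starting material 1.6 times as fast as the target step, and by 10.0 d starting material reads 0% with cross product at 71.0%. For a flask like theta with the charge of second substrate cut to 0.500 equiv, the exponent gives odds 0.239, or 19.3% cross product. That flask holds 19.9% cross product, and the lead passes to isomer of the product at 46.0%.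

(Readings and results come from a simulation from invented constants; noise was put on by code.)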